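Work with the fraction left in cedar, not the fraction made.

in all of them: substrate 1.2 M

| charge | capture agent | free catalyst | temperature | remark | time |
|---|---|---|---|---|---|
| cedar | 0.36 M | 9 mM | 100 °C | the very flask that is asked about, followed so far |  |
| oak | 0.36 M | 9 mM | 95 °C | run made earlier |  |
| flask | 0.360 M | 9.0 mM | 100 °C |  | 10 h |

| run | time / h | product / % | substrate / % |
|---|---|---|---|
| cedar | 1.50 | 36.1 | 64.2 |
| cedar | 3.00 | 52.3 | 45.3 |
| cedar | 5.00 | 63.6 | 38.0 |
| cedar | 6.00 | 66.1 | 33.9 |
| cedar | 8.00 | 69.6 | 30.2 |
| oak | 1.50 | 27.7 | 70.3 |
| oak | 3.00 | 45.1 | 53.8 |
| oak | 5.00 | 57.2 | 41.9 |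
| oak | 6.00 | 60.6 | 38.2 |
| oak | 8.00 | 66.3 | 31.4 |

(each reading ± 1 percentage point)

- product, in percent of the substrate first charged, at 10 h
- what to do for the largest gain in product; "none" if nothing gains more than 2 percentage points (east / south / south-west / north / none)
- product present, with what was taken out counted in, in percent of the substrate first charged, after east
- product present, with what was taken out counted in, in percent of the substrate first charged, after south

- east: at 10 h add free catalyst, 100% of the amount charged, then wait 20 h
- south: at 10 h raise the temperature by 20 K, then wait 20 h
- south-west: at 10 h take out 90% of the product then present, then wait 20 h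
- north: change nothing and wait 20 h more

- what is taken out of product is counted as made
- the numbers in the tables scatter with a standard deviation of 1 percentage point
- additions bring no volume worth counting

Take "left" as the mean of the substrate reading and what the product reading leaves open, and write L for ln(charged/left). A steady pseudo-first-order loss would double L from 3.00 h to 6.00 h. Cedar goes from 0.766 to 1.08, less than double, so the catalyst is dying. If its activity decays at 0.295 h⁻¹, L climbs towards a ceiling of 1.30. Call this ceiling the reach of the charge, the value of L that one catalyst charge can buy before it dies.

Now turn the settings by hand. Time: at 10 h cedar has spent 1.24, so 29.1% is left and 70.9% is made. The unspent reach is 0.0683, so waiting adds 1.9 percentage points. Heat: between 6.00 h and 8.00 h, L rose by 0.176 in oak and by 0.112 in cedar. The hotter run is thus tiring sooner, so in this reckoning heat buys a part of the unspent reach, and south ends somewhere under the 72.8% that spending it in full gives. Taking out product: this reckoning holds no term for product, so it gives the gain of waiting. Catalyst: an equal fresh charge brings a fresh reach, giving 92.6%.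

The forecast gave 71.8% (70.5% to 73%), chose east, and put east at 93% (86% to 96%) and south at 73% (72% to 76%), reading “catalyst loss with a higher activation energy than the reaction”.

The simulation gives 71.2% and the choice east, with 90.8% after east and 72.3% after south. The gains are 20 points for east, 6.1 points for south-west, 2.3 points for north and 1.1 points for south.

    substrate + free catalyst → catalyst intermediate (k = 41.0 L mol⁻¹ h⁻¹, Ea = 72.0 kJ mol⁻¹)
    catalyst intermediate ⇌ free catalyst + product (K = 14.0 M, k = 860 h⁻¹, Ea = 89.0 kJ mol⁻¹, ΔH = −47.0 kJ mol⁻¹)
    catalyst intermediate + capture agent → trapped intermediate (k = 11.0 L mol⁻¹ h⁻¹, Ea = 81.0 kJ mol⁻¹)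
    (constants at 100 °C)

Cedar's catalyst sits as free catalyst (6.70%) or trapped intermediate (92.8%) at 10.0 h, with 0.514% as catalyst intermediate, so one decay describes it. Capture and the way back act together: product at 10 h is 71.2%, but 96.7% with capture struck out and 88.5% with the way back struck out. Taking out product gains 6.1 points, against 2.3 points for waiting. In the neighbour flask with 0.22 M of capture agent, take decay proportional to c(capture agent) and reach inverse to it: reach 2.13, product 83.2%. The computed product is 81.9%.

The runs stem from a simulated flask for an exercise, and the scatter is random.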